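Ring A = C1(OMe)=C2(Me)–C3(=O)–C4(spiro)–C5(=O)–C6(Me)2; ring B = C4–C7H2–C8(4-methylpent-3-enyl)=C9H–C10H2–C11H(i-Pr).
Retrosynthesis: cut O–CH3 at C1, then C5–C6 (Dieckmann) and C1–C2 (C-acylation), which opens ring A to an ethyl ketone (C3) and a methyl ester (C5) on C4; then cut C4–C7 while rejoining the C3 oxygen to C9 (retro-Claisen) to reach a 2-alkenyl-3,4-dihydro-2H-pyran; finally cut C8–C9, O–C9 and C4–C11.
Enabling feature: C3(=O)–C4–C7–C8=C9 is a γ,δ-unsaturated ketone, so O, C3, C4 and C9, C8, C7 can be refolded into a cyclic allyl vinyl ether bridged by C10–C11; with C3 as ketone and C5 as ester the two carbonyl arms on C4 stay distinguishable.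
Forward order: dihydropyran (Michael addition, hemiacetal), alkenyl arm onto C9, carbocyclic ring B by Claisen ring contraction, ring A by acylation and Dieckmann closure, O-methylation last.
Stereochemistry: C11 from the amine-catalysed Michael addition; C9 (temporary) from addition to the oxocarbenium ion anti to the isopropyl group; C4 from C9 by the suprafacial [3,3] shift.

Key step: step 5

Remark on locants: pyrans 4, 5 and 10 carry ring locants O1, C2–C6; pyran C2, C4 and C5 are C9, C11 and C4 of the target.
Assumption: the usual shielding model for iminium ions of (S)-diarylprolinol silyl ethers (nucleophile anti to the diaryl(silyloxy)methyl group on the E,s-trans iminium ion) is taken to give the (S) centre; were the sense opposite, the (R)-catalyst would be used and nothing else changes.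

**Step 1**
Reactants: 1 methyl 3-oxopentanoate; 2 (E)-4-methylpent-2-enal
Product: 4 methyl (4S)-6-ethyl-2-hydroxy-4-isopropyl-3,4-dihydro-2H-pyran-5-carboxylate, via open-chain Michael adduct 3 (not isolated)
Conditions: (S)-α,α-diphenylprolinol trimethylsilyl ether (10 mol %), PhCO2H (10 mol %), CH2Cl2, 0 °C → rt
Reagents that add atoms: none
Why: Iminium-activated enantioselective Michael addition of the β-keto ester to the enal, followed by hemiacetalisation of the ketone enol onto the freed aldehyde, should set pyran C4 as S because the nucleophile adds to the iminium face remote from the diphenyl(silyloxy)methyl group.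

**Step 2**
Reactants: 4 methyl (4S)-6-ethyl-2-hydroxy-4-isopropyl-3,4-dihydro-2H-pyran-5-carboxylate
Product: 5 methyl (4S)-2-acetoxy-6-ethyl-4-isopropyl-3,4-dihydro-2H-pyran-5-carboxylate
Conditions: Ac2O, Et3N, DMAP (cat.), CH2Cl2, 0 °C
Reagents that add atoms: acetic anhydride, CC(=O)OC(C)=O
Why: DMAP-catalysed O-acetylation of the lactol hydroxyl gives an anomeric acetate that a Lewis acid can ionise, leaving the enol ether, the ester and C4 untouched; the anomeric configuration is lost in step 4 and does not matter.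

**Step 3**
Reactants: 6 6-methylhept-5-en-2-one
Product: 7 2,4,6-triisopropyl-N'-(6-methylhept-5-en-2-ylidene)benzenesulfonohydrazide
Conditions: 2,4,6-(i-Pr)3C6H2SO2NHNH2, HCl (cat.), MeOH, rt
Reagents that add atoms: 2,4,6-triisopropylbenzenesulfonohydrazide, CC(C)c1cc(C(C)C)c(S(=O)(=O)NN)c(C(C)C)c1
Why: Acid-catalysed condensation of the methyl ketone with the sulfonohydrazide gives the arylsulfonylhydrazone required for a Shapiro reaction; the trisubstituted alkene is inert.

**Step 4**
Reactants: 7 2,4,6-triisopropyl-N'-(6-methylhept-5-en-2-ylidene)benzenesulfonohydrazide; 5 methyl (4S)-2-acetoxy-6-ethyl-4-isopropyl-3,4-dihydro-2H-pyran-5-carboxylate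
Product: 10 methyl (2S,4S)-6-ethyl-4-isopropyl-2-(6-methylhepta-1,5-dien-2-yl)-3,4-dihydro-2H-pyran-5-carboxylate, via (6-methylhepta-1,5-dien-2-yl)lithium 8 (not isolated), via chloro(6-methylhepta-1,5-dien-2-yl)zinc 9 (not isolated)
Conditions: 7, n-BuLi (2.05 equiv), THF, −78 → 0 °C; ZnCl2, THF, −78 → 0 °C; then 5, BF3·OEt2, CH2Cl2, −78 → −20 °C
Reagents that add atoms: n-butyllithium, [Li]CCCC (lithium of 8 only); zinc chloride, Cl[Zn]Cl (zinc and chlorine of 9 only)
Why: A Shapiro reaction (dianion formation at the methyl group, loss of sulfinate and N2) gives the 1-alken-2-yllithium, transmetalation gives the milder alkenylzinc chloride, and BF3·OEt2 ionises the anomeric acetate to a ring oxocarbenium ion that the alkenylzinc captures (C-glycosylation-type substitution); attack should occur anti to the C4 isopropyl group, held pseudoaxial by allylic strain with the C5 ester, to give the 2,4-trans (2S,4S) isomer.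

**Step 5**
Reactants: 10 methyl (2S,4S)-6-ethyl-4-isopropyl-2-(6-methylhepta-1,5-dien-2-yl)-3,4-dihydro-2H-pyran-5-carboxylate
Product: 11 methyl (1R,6S)-6-isopropyl-3-(4-methylpent-3-en-1-yl)-1-propanoylcyclohex-3-ene-1-carboxylate
Conditions: PhMe (0.05 M, degassed), 2,6-di-tert-butyl-4-methylphenol (cat.), base-washed sealed tube, 180 °C
Reagents that add atoms: none
Why: Thermal Claisen ([3,3]-sigmatropic) rearrangement of the cyclic allyl vinyl ether C5=C6–O1–C2–C(=CH2): the exocyclic methylene bonds to C5 as O1–C2 breaks, the ring oxygen becomes the propanoyl carbonyl and the alkene moves into the new ring; the closest known reaction types are the thermal isomerisation of 2-alkenyl-3,4-dihydro-2H-pyrans to 4-acylcyclohexenes and the Claisen rearrangement of O-allyl enol ethers of β-keto esters. Ring B closes as a six-membered carbocycle by contraction of the oxacycle through a boat-like (bicyclo[2.2.2]octene-type) transition state, the only one available because the C3–C4 bridge ties the six reacting atoms together and the alkenyl arm must stand axial on C2. The new quaternary centre (C4 of the target) is controlled by C2: the shift is suprafacial, so the methylene reaches C5 only on the face carrying the alkenyl arm, and since that face is anti to isopropyl in the 2,4-trans isomer the propanoyl group ends cis to isopropyl, (1R,6S); the isopropyl-bearing centre is not involved. The step needs the [3,3] path to outrun cycloreversion (retro-hetero-Diels–Alder) and ionisation of the allylic C–O bond, either of which would erase the configuration and the ring-B regiochemistry; the alkyl (not alkoxy) substituent at C2, acid-free dilute conditions and the gain of a ketone carbonyl and a trisubstituted ring alkene at the cost of the vinylogous carbonate are relied on for this.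

**Step 6**
Reactants: 11 methyl (1R,6S)-6-isopropyl-3-(4-methylpent-3-en-1-yl)-1-propanoylcyclohex-3-ene-1-carboxylate; 12 2-methylpropanoyl chloride
Product: 13 methyl (1R,6S)-1-(2,4-dimethyl-3-oxopentanoyl)-6-isopropyl-3-(4-methylpent-3-en-1-yl)cyclohex-3-ene-1-carboxylate
Conditions: MgBr2·OEt2, i-Pr2NEt, CH2Cl2, 0 °C → rt
Reagents that add atoms: none
Why: Soft enolisation of the chelating β-keto ester at its only enolisable position (the ethyl CH2) and C-acylation by the acid chloride (crossed Claisen-type acylation) give the β-diketone as its magnesium chelate, which suppresses O-acylation; the quaternary centre cannot epimerise and the new CH(CH3) centre is lost on enolisation.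

**Step 7**
Reactants: 13 methyl (1R,6S)-1-(2,4-dimethyl-3-oxopentanoyl)-6-isopropyl-3-(4-methylpent-3-en-1-yl)cyclohex-3-ene-1-carboxylate
Product: 14 (6R,11S)-11-isopropyl-2,2,4-trimethyl-8-(4-methylpent-3-en-1-yl)spiro[5.5]undec-8-ene-1,3,5-trione
Conditions: LiN(i-Pr)2 (3 equiv), THF, −78 °C → rt; then aq. HCl
Reagents that add atoms: none
Why: Dieckmann (intramolecular Claisen) condensation through the 1,3-dianion of the β-diketone: beyond the acidic CH(CH3) the only α-hydrogen is the isopropyl methine, whose carbanion attacks the neighbouring ester (6-exo-trig), and the product is held as the stabilised enolate of the cyclic 1,3-dione, which drives closure of ring A without touching a stereocentre.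

**Step 8**
Reactants: 14 (6R,11S)-11-isopropyl-2,2,4-trimethyl-8-(4-methylpent-3-en-1-yl)spiro[5.5]undec-8-ene-1,3,5-trione
Product: 15 (6R,11S)-11-isopropyl-3-methoxy-2,4,4-trimethyl-8-(4-methylpent-3-en-1-yl)spiro[5.5]undeca-2,8-diene-1,5-dione (CNP0419264.1)
Conditions: Me3SiCHN2, MeOH/PhMe, 0 °C → rt
Reagents that add atoms: (trimethylsilyl)diazomethane, C[Si](C)(C)C=[N+]=[N-]
Why: O-methylation of the vinylogous acid (enolised 1,3-dione) with a diazomethane equivalent alkylates oxygen only; the enol oxygen flanked by the gem-dimethyl carbon is less hindered than the one next to the spiro centre and its cis isopropyl group, so the 3-methoxy-2-en-1-one of the target should predominate.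

**Compound list**
1 | methyl 3-oxopentanoate | CCC(=O)CC(=O)OC | starting material
2 | (E)-4-methylpent-2-enal | CC(C)/C=C/C=O | starting material
3 | methyl (3S)-3-isopropyl-5-oxo-2-propanoylpentanoate (open-chain Michael adduct, C2 epimers) | CCC(=O)C(C(=O)OC)[C@H](C(C)C)CC=O | intermediate
4 | methyl (4S)-6-ethyl-2-hydroxy-4-isopropyl-3,4-dihydro-2H-pyran-5-carboxylate (lactol, both anomers) | CCC1=C(C(=O)OC)[C@H](C(C)C)CC(O)O1 | intermediate
5 | methyl (4S)-2-acetoxy-6-ethyl-4-isopropyl-3,4-dihydro-2H-pyran-5-carboxylate (both anomers) | CCC1=C(C(=O)OC)[C@H](C(C)C)CC(OC(C)=O)O1 | intermediate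
6 | 6-methylhept-5-en-2-one | CC(=O)CCC=C(C)C | starting material
7 | 2,4,6-triisopropyl-N'-(6-methylhept-5-en-2-ylidene)benzenesulfonohydrazide | CC(CCC=C(C)C)=NNS(=O)(=O)c1c(C(C)C)cc(C(C)C)cc1C(C)C | intermediate
8 | (6-methylhepta-1,5-dien-2-yl)lithium | [Li]C(=C)CCC=C(C)C | intermediate
9 | chloro(6-methylhepta-1,5-dien-2-yl)zinc | Cl[Zn]C(=C)CCC=C(C)C | intermediate
10 | methyl (2S,4S)-6-ethyl-4-isopropyl-2-(6-methylhepta-1,5-dien-2-yl)-3,4-dihydro-2H-pyran-5-carboxylate (2,4-trans) | CCC1=C(C(=O)OC)[C@H](C(C)C)C[C@@H](C(=C)CCC=C(C)C)O1 | intermediate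
11 | methyl (1R,6S)-6-isopropyl-3-(4-methylpent-3-en-1-yl)-1-propanoylcyclohex-3-ene-1-carboxylate (propanoyl cis to isopropyl) | CCC(=O)[C@]1(CC(CCC=C(C)C)=CC[C@H]1C(C)C)C(=O)OC | intermediate
12 | 2-methylpropanoyl chloride | CC(C)C(Cl)=O | starting material
13 | methyl (1R,6S)-1-(2,4-dimethyl-3-oxopentanoyl)-6-isopropyl-3-(4-methylpent-3-en-1-yl)cyclohex-3-ene-1-carboxylate (side-chain CH(CH3) epimers and enols) | CC(C)C(=O)C(C)C(=O)[C@]1(CC(CCC=C(C)C)=CC[C@H]1C(C)C)C(=O)OC | intermediate
14 | (6R,11S)-11-isopropyl-2,2,4-trimethyl-8-(4-methylpent-3-en-1-yl)spiro[5.5]undec-8-ene-1,3,5-trione (drawn as triketone, present as its enols) | CC1C(=O)[C@]2(CC(CCC=C(C)C)=CC[C@H]2C(C)C)C(=O)C(C)(C)C1=O | intermediate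
15 | (6R,11S)-11-isopropyl-3-methoxy-2,4,4-trimethyl-8-(4-methylpent-3-en-1-yl)spiro[5.5]undeca-2,8-diene-1,5-dione | COC1=C(C)C(=O)[C@]2(CC(CCC=C(C)C)=CC[C@H]2C(C)C)C(=O)C1(C)C | target

**Step count and risks**
Total: 8 steps. Longest linear sequence: 7 steps (1, 2, 4, 5, 6, 7, 8).

Step 4. What may go wrong: ionisation of the anomeric acetate is slowed by the electron-poor ring oxygen and may lose out to elimination of acetic acid (4H-pyran formation); attack on the nearly flat oxocarbenium ion may show poor facial selectivity; the Lewis acid may ionise the allylic C–O bond of the product. Fallback, setting out from lactol 4 and ketone 6 and returning at 10: replace substitution under substrate control by carbonyl addition under catalyst control.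
- Ketone 6 is converted with LiN(i-Pr)2 and PhNTf2 (THF, −78 °C, kinetic enolate) into 6-methylhepta-1,5-dien-2-yl trifluoromethanesulfonate F1.
- F1 is coupled with the open-chain aldehyde tautomer of 4 by the Nozaki–Hiyama–Kishi reaction (CrCl2, NiCl2 cat., chiral sulfonamide ligand). The ligand fixes the carbinol configuration and should give methyl (3S,5S)-5-hydroxy-3-isopropyl-10-methyl-6-methylidene-2-propanoylundec-9-enoate F2.
- Mild cyclodehydration (PPTS, 4 Å molecular sieves, PhMe) closes F2 to 10. The carbinol oxygen becomes the ring oxygen, so its C–O bond is never broken and the configuration at C2 is retained.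

Step 5. What may go wrong: cycloreversion to oxadiene and triene, or ionisation of the allylic C–O bond, may compete with the boat-constrained [3,3] shift and scramble configuration and regiochemistry; the shift may also be too slow below the decomposition range. Fallback, setting out from enal 2 and returning at 13: the same ring contraction at the lactone oxidation level (Ireland–Claisen), which runs near 100 °C.
- Enal 2 and dimethyl malonate under the amine catalyst of step 1 give dimethyl 2-[(3S)-2-methyl-5-oxopentan-3-yl]propanedioate F3.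
- Ligand-controlled Nozaki–Hiyama–Kishi coupling with 6-methylhepta-1,5-dien-2-yl trifluoromethanesulfonate F1 gives dimethyl 2-[(3S,5S)-5-hydroxy-2,10-dimethyl-6-methylideneundec-9-en-3-yl]propanedioate F4.
- PPTS lactonises F4 to methyl (4S,6S)-4-isopropyl-6-(6-methylhepta-1,5-dien-2-yl)-2-oxooxane-3-carboxylate F5.
- t-BuMe2SiOTf/Et3N gives the silyl ketene acetal methyl (2S,4S)-6-[(tert-butyldimethylsilyl)oxy]-4-isopropyl-2-(6-methylhepta-1,5-dien-2-yl)-3,4-dihydro-2H-pyran-5-carboxylate F6.
- Heating F6 in PhMe should give, through the same boat-like array, 1-(tert-butyldimethylsilyl) 1-methyl (1S,6S)-6-isopropyl-3-(4-methylpent-3-en-1-yl)cyclohex-3-ene-1,1-dicarboxylate F7.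
- Aqueous work-up hydrolyses F7 to (1R,6S)-6-isopropyl-1-(methoxycarbonyl)-3-(4-methylpent-3-en-1-yl)cyclohex-3-ene-1-carboxylic acid F8, with the acid cis to isopropyl.
- Oxalyl chloride gives methyl (1S,6S)-1-(chlorocarbonyl)-6-isopropyl-3-(4-methylpent-3-en-1-yl)cyclohex-3-ene-1-carboxylate F9.
- F9 C-acylates the lithium enolate of 2-methylpentan-3-one (LiN(i-Pr)2, THF, −78 °C, deprotonation at CH2) to give 13.

Step 8. What may go wrong: methylation at the other enol oxygen gives the regioisomeric vinylogous ester; the hindered closure of step 7 may also stall. Fallback, setting out from 11 and returning at 15: fix the methoxy position by construction before ring A is closed.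
- 11 is converted (LiN(i-Pr)2, Me3SiCl, THF, −78 °C) into methyl (1R,6S)-6-isopropyl-3-(4-methylpent-3-en-1-yl)-1-[1-(trimethylsilyloxy)prop-1-en-1-yl]cyclohex-3-ene-1-carboxylate F10.
- Mukaiyama-type addition of F10 to 1,1,1-trimethoxy-2-methylpropane (Me3SiOTf cat., CH2Cl2, −78 °C) gives methyl (1R,6S)-1-(3,3-dimethoxy-2,4-dimethylpentanoyl)-6-isopropyl-3-(4-methylpent-3-en-1-yl)cyclohex-3-ene-1-carboxylate F11.
- KN(SiMe3)2 (excess, THF, −78 → 0 °C) first eliminates methanol to methyl (1R,6S)-1-(3-methoxy-2,4-dimethylpent-2-enoyl)-6-isopropyl-3-(4-methylpent-3-en-1-yl)cyclohex-3-ene-1-carboxylate F12.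
- The only acidic position of F12 is the γ-methine; its extended enolate closes onto the ester (vinylogous Dieckmann) to give 15 with the methoxy group on C1.

**Further compounds**
F1 | step 4 | 6-methylhepta-1,5-dien-2-yl trifluoromethanesulfonate | C=C(CCC=C(C)C)OS(=O)(=O)C(F)(F)F
F2 | step 4 | methyl (3S,5S)-5-hydroxy-3-isopropyl-10-methyl-6-methylidene-2-propanoylundec-9-enoate | CCC(=O)C(C(=O)OC)[C@H](C(C)C)C[C@H](O)C(=C)CCC=C(C)C
F3 | step 5 | dimethyl 2-[(3S)-2-methyl-5-oxopentan-3-yl]propanedioate | COC(=O)C(C(=O)OC)[C@H](C(C)C)CC=O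
F4 | step 5 | dimethyl 2-[(3S,5S)-5-hydroxy-2,10-dimethyl-6-methylideneundec-9-en-3-yl]propanedioate | COC(=O)C(C(=O)OC)[C@H](C(C)C)C[C@H](O)C(=C)CCC=C(C)C
F5 | step 5 | methyl (4S,6S)-4-isopropyl-6-(6-methylhepta-1,5-dien-2-yl)-2-oxooxane-3-carboxylate | O=C1C(C(=O)OC)[C@H](C(C)C)C[C@@H](C(=C)CCC=C(C)C)O1
F6 | step 5 | methyl (2S,4S)-6-[(tert-butyldimethylsilyl)oxy]-4-isopropyl-2-(6-methylhepta-1,5-dien-2-yl)-3,4-dihydro-2H-pyran-5-carboxylate | CC(C)(C)[Si](C)(C)OC1=C(C(=O)OC)[C@H](C(C)C)C[C@@H](C(=C)CCC=C(C)C)O1
F7 | step 5 | 1-(tert-butyldimethylsilyl) 1-methyl (1S,6S)-6-isopropyl-3-(4-methylpent-3-en-1-yl)cyclohex-3-ene-1,1-dicarboxylate | CC(C)(C)[Si](C)(C)OC(=O)[C@]1(CC(CCC=C(C)C)=CC[C@H]1C(C)C)C(=O)OC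
F8 | step 5 | (1R,6S)-6-isopropyl-1-(methoxycarbonyl)-3-(4-methylpent-3-en-1-yl)cyclohex-3-ene-1-carboxylic acid | OC(=O)[C@]1(CC(CCC=C(C)C)=CC[C@H]1C(C)C)C(=O)OC
F9 | step 5 | methyl (1S,6S)-1-(chlorocarbonyl)-6-isopropyl-3-(4-methylpent-3-en-1-yl)cyclohex-3-ene-1-carboxylate | ClC(=O)[C@]1(CC(CCC=C(C)C)=CC[C@H]1C(C)C)C(=O)OC
F10 | step 8 | methyl (1R,6S)-6-isopropyl-3-(4-methylpent-3-en-1-yl)-1-[1-(trimethylsilyloxy)prop-1-en-1-yl]cyclohex-3-ene-1-carboxylate | CC=C(O[Si](C)(C)C)[C@]1(CC(CCC=C(C)C)=CC[C@H]1C(C)C)C(=O)OC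
F11 | step 8 | methyl (1R,6S)-1-(3,3-dimethoxy-2,4-dimethylpentanoyl)-6-isopropyl-3-(4-methylpent-3-en-1-yl)cyclohex-3-ene-1-carboxylate | CC(C)C(OC)(OC)C(C)C(=O)[C@]1(CC(CCC=C(C)C)=CC[C@H]1C(C)C)C(=O)OC
F12 | step 8 | methyl (1R,6S)-1-(3-methoxy-2,4-dimethylpent-2-enoyl)-6-isopropyl-3-(4-methylpent-3-en-1-yl)cyclohex-3-ene-1-carboxylate | CC(C)C(OC)=C(C)C(=O)[C@]1(CC(CCC=C(C)C)=CC[C@H]1C(C)C)C(=O)OC
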